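**Plan**
1. Retrosynthesis: the lactone C16–O bond is opened to a hydroxy acid, then C15–C16 and C1–C2 are cut together. This works because C16–C15(=C17)–C1 is a 2-carboxyallyl unit whose C1 sits on the carbinol C2 of the 14-membered ring: the retron of a terminal allene C1=C15=C17 that takes CO2 at its central carbon and the C2 aldehyde at its substituted end.
2. The linear allenyl enal is cut further at C17 (Crabbé homologation), C13–C14 (propargylation of a C13 enal), C13–O (allylic oxidation), C2–C3 and C4–C18 (carboalumination/formaldehyde) and C5–C6 (neryl bromide alkylation).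
3. Forward: nerol → (2E,6Z)-farnesol → C13 enal → homoallenyl carbinol → epoxy acetate → allenyl enal. One nickel/CO2 step then closes the 14-membered carbocycle and brings in C16; lactonisation closes the five-membered ring last.
4. Stereochemistry: 7Z from nerol, 3E from syn-carboalumination, 11E from the selenium dioxide oxidation. C11, C12 (erythro epoxidation) and C13 come from a Sharpless kinetic resolution; C13 is then inverted by Mitsunobu acetylation (threo). C1 and C2 come from the chair-like allyl transfer in the key step.

Key step: step 12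

Remark: the target is taken as drawn, i.e. 3E, 7Z (neryl-type C7=C8), trans-11,12-epoxide, threo C12/C13 and cis-fused lactone. In the text, atoms carry the target's numbering: ring C1–C14 (C1 ring-fusion CH, C2 lactone O–CH, C13 CHOAc), C15 lactone α-carbon, C16 C=O, C17 exocyclic CH2, C18–C20 the methyls on C4, C8, C12.

Step 1
Reactants: 1 nerol
Product: 2 neryl bromide
Conditions: PBr3 (0.4 equiv), pyridine (cat.), Et2O, −10 °C
Reagents that add atoms: phosphorus tribromide, BrP(Br)Br
Why: Low-temperature bromination of the primary allylic alcohol with PBr3 proceeds by direct substitution without allylic shift, so the Z geometry of the later C7=C8 bond is kept.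

Step 2
Reactants: 2 neryl bromide
Product: 4 (5Z)-6,10-dimethylundeca-5,9-dien-1-yne, via silylated enyne 3 (not isolated)
Conditions: 1-(trimethylsilyl)propyne, n-BuLi, THF, −78 °C; then 2, −78 °C to 0 °C; crude, K2CO3 (cat.), MeOH, rt
Reagents that add atoms: 1-(trimethylsilyl)propyne, CC#C[Si](C)(C)C
Why: The propargylic lithium reagent alkylates the primary allylic bromide at the bromide-bearing carbon (the silyl group suppresses the allenyl mode), which forms C5–C6 without touching the Z alkene, and methanolysis of the C–Si bond then frees the terminal alkyne.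

Step 3
Reactants: 4 (5Z)-6,10-dimethylundeca-5,9-dien-1-yne
Product: 6 (2E,6Z)-farnesol, via alkenylalane 5 (not isolated)
Conditions: AlMe3 (2 equiv), Cp2ZrCl2 (0.25 equiv), CH2Cl2, 0 °C to rt; evaporate; n-BuLi, THF, −78 °C; (CH2O)n, rt; 1 M HCl
Reagents that add atoms: trimethylaluminium, C[Al](C)C; formaldehyde (as paraformaldehyde), C=O
Why: Negishi zirconium-catalysed carboalumination adds CH3 and Al syn across the terminal alkyne with the methyl on the internal carbon, and after activation with n-BuLi the alkenyl–aluminium bond is hydroxymethylated with retention, which sets the 3E alkene and brings in C2 at the alcohol level.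

Step 4
Reactants: 6 (2E,6Z)-farnesol
Product: 7 (2E,6Z)-farnesyl tert-butyldiphenylsilyl ether
Conditions: TBDPSCl, imidazole, CH2Cl2, rt
Reagents that add atoms: tert-butyl(chloro)diphenylsilane, CC(C)(C)[Si](Cl)(c1ccccc1)c1ccccc1
Why: Standard silylation of the primary alcohol; the TBDPS ether masks the C2 oxygen through the oxidative, organometallic and Mitsunobu steps and is removed with buffered fluoride in step 10.

Step 5
Reactants: 7 (2E,6Z)-farnesyl tert-butyldiphenylsilyl ether
Product: 9 (2E,6Z,10E)-12-silyloxy-2,6,10-trimethyldodeca-2,6,10-trienal (C13 enal), via terminal allylic alcohol 8 (not isolated)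
Conditions: SeO2 (0.1 equiv), t-BuOOH (2 equiv), salicylic acid (0.1 equiv), CH2Cl2, 0 °C to rt; crude, MnO2, CH2Cl2, rt
Reagents that add atoms: tert-butyl hydroperoxide, CC(C)(C)OO (oxygen passed on through the SeO2 catalyst)
Why: Selenium dioxide-catalysed allylic oxidation (ene reaction, then 2,3-sigmatropic shift) attacks the most electron-rich and least hindered terminal trisubstituted alkene at its E-methyl group, so C13 is oxygenated with 11E geometry, and MnO2 converges alcohol and aldehyde to the enal while the C3=C4 alkene is deactivated by the allylic silyl ether.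

Step 6
Reactants: 9 C13 enal
Product: 10 racemic homopropargylic alcohol
Conditions: Zn dust, propargyl bromide, THF, 0 °C to rt; sat. aq. NH4Cl
Reagents that add atoms: propargyl bromide, C#CCBr
Why: Zinc Barbier propargylation, in which the allenylzinc formed in the flask adds to the aldehyde carbonyl through its γ-carbon in a cyclic transition state, gives the 1,2-adduct with C13–C14 formed; C13 is racemic here and is resolved in step 8.

Step 7
Reactants: 10 racemic homopropargylic alcohol
Product: 12 racemic homoallenyl allylic alcohol, via propargylic amine 11 (not isolated)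
Conditions: CuI (0.5 equiv), (CH2O)n (2.5 equiv), Cy2NH (1.8 equiv), dioxane, reflux
Reagents that add atoms: formaldehyde (as paraformaldehyde), C=O
Why: Crabbé homologation, in which the copper-mediated Mannich reaction gives the propargylic amine 11 that undergoes 1,5-hydride transfer and loses the imine, turns the terminal alkyne into the terminal allene (C17 added) and tolerates the free hydroxyl group.

Step 8
Reactants: 12 racemic homoallenyl allylic alcohol
Product: 13 (5S,6S,7S)-epoxy alcohol
Conditions: Ti(OiPr)4 (0.2 equiv), L-(+)-DIPT (0.25 equiv), t-BuOOH (0.6 equiv), 4 Å MS, CH2Cl2, −20 °C, stopped near half conversion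
Reagents that add atoms: tert-butyl hydroperoxide, CC(C)(C)OO
Why: Sharpless kinetic resolution–epoxidation, in which the L-(+)-tartrate catalyst epoxidises the 13S enantiomer fast on the face that gives the erythro 11S,12S,13S epoxy alcohol (the 13R enantiomer is left and separated), sets C11 and C12 and selects C13, and only the allylic-alcohol alkene reacts, not the other trisubstituted alkenes or the allene.

Step 9
Reactants: 13 (5S,6S,7S)-epoxy alcohol
Product: 14 (5R,6R,7S)-epoxy acetate
Conditions: AcOH, PPh3, DIAD, toluene, 0 °C to rt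
Reagents that add atoms: acetic acid, CC(=O)O
Why: Mitsunobu esterification displaces the activated C13 hydroxyl by acetate in an SN2 step with inversion, which turns the erythro alcohol into the threo 13R acetate of the target in one step (the C12 descriptor changes from S to R only through the new CIP ranking).

Step 10
Reactants: 14 (5R,6R,7S)-epoxy acetate
Product: 15 C2 allylic alcohol
Conditions: TBAF, AcOH (1:1), THF, rt
Reagents that add atoms: none
Why: Fluoride cleaves the Si–O bond, and buffering with acetic acid keeps the medium non-basic so that the C13 acetate is neither cleaved nor shifted and the epoxide stays intact.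

Step 11
Reactants: 15 C2 allylic alcohol
Product: 16 allenyl enal
Conditions: MnO2 (excess), CH2Cl2, rt
Reagents that add atoms: none
Why: MnO2 oxidises only the primary allylic alcohol and stops at the aldehyde, giving the 2E enal without touching the allene, the epoxide or the acetate.

Step 12
Reactants: 16 allenyl enal
Product: 19 2-[(1S,2S,3E,7Z,11S,12R,13R)-13-acetoxy-11,12-epoxy-2-hydroxy-4,8,12-trimethylcyclotetradeca-3,7-dien-1-yl]prop-2-enoic acid, via allylnickel carboxylate 17 (not isolated), via nickel alkoxide carboxylate 18 (not isolated)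
Conditions: Ni(cod)2 (1.2 equiv), DBU (3 equiv), CO2 (1 atm), THF, 0 °C; 16 added by syringe pump (final 2 mM), then rt; cold aq. NH4Cl/HCl to pH 4
Reagents that add atoms: carbon dioxide, O=C=O
Why: Proposed new method: zerovalent nickel with DBU binds the terminal C15=C17 bond of the allene and couples it oxidatively with CO2 at the central carbon (C15–C16) to give the η3-allylnickel carboxylate 17, whose σ-allyl form (nickel on C17) transfers the substituted terminus C1 to the tethered enal carbon C2 through a six-membered chair, closing the 14-membered carbocycle in a 14-exo-trig mode (the lactone ring is not closed here). The closest known reaction type is the nickel-mediated sequential coupling of a terminal allene, CO2 and an aryl aldehyde, here run with a conjugated enal in an intramolecular, macrocyclising format. C1 and C2 are set together: the allyl terminus carries C14 cis to C17 and trans to the carboxylate (as in 2-carboxyallyl metals) and the C3 alkenyl group of the aldehyde sits equatorial, which gives the syn adduct with H-1 and H-2 cis. Their sense relative to C13 should follow from the transition state that keeps C2–C1–C14–C13–C12 extended with the C1–C15 bond anti to the C13 acetate (no syn-pentane contact), which is the 1S,2S arrangement. The step needs chemoselectivity for the allene over the enal (the cumulated π bond should couple with CO2 faster than a nickel–enal complex reacts), regioselectivity (CO2 at the central carbon, aldehyde at C1 by allylic transposition) and ring closure over oligomerisation, the last secured by slow addition at high dilution.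

Step 13
Reactants: 19 hydroxy acid
Product: 20 CNP0146076.3 (target)
Conditions: DIC, DMAP (cat.), CH2Cl2, 0 °C to rt
Reagents that add atoms: none
Why: Carbodiimide activation of the acid with DMAP catalysis closes the five-membered lactone onto the cis-disposed C2 hydroxyl (5-exo-trig acyl substitution) under neutral conditions that spare the epoxide and the acetate.

**Compound list**
1 | nerol, (2Z)-3,7-dimethylocta-2,6-dien-1-ol | CC(C)=CCC/C(C)=C\CO | starting material
2 | neryl bromide, (2Z)-1-bromo-3,7-dimethylocta-2,6-diene | CC(C)=CCC/C(C)=C\CBr | intermediate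
3 | (5Z)-6,10-dimethyl-1-(trimethylsilyl)undeca-5,9-dien-1-yne | C[Si](C)(C)C#CCC/C=C(/C)CCC=C(C)C | intermediate
4 | (5Z)-6,10-dimethylundeca-5,9-dien-1-yne | C#CCC/C=C(/C)CCC=C(C)C | intermediate
5 | dimethyl[(1E,5Z)-2,6,10-trimethylundeca-1,5,9-trien-1-yl]alane | C[Al](C)/C=C(\C)CC/C=C(/C)CCC=C(C)C | intermediate
6 | (2E,6Z)-farnesol, (2E,6Z)-3,7,11-trimethyldodeca-2,6,10-trien-1-ol | OC/C=C(\C)CC/C=C(/C)CCC=C(C)C | intermediate
7 | tert-butyl(diphenyl){[(2E,6Z)-3,7,11-trimethyldodeca-2,6,10-trien-1-yl]oxy}silane | CC(C)(C)[Si](c1ccccc1)(c1ccccc1)OC/C=C(\C)CC/C=C(/C)CCC=C(C)C | intermediate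
8 | (2E,6Z,10E)-12-{[tert-butyl(diphenyl)silyl]oxy}-2,6,10-trimethyldodeca-2,6,10-trien-1-ol | CC(C)(C)[Si](c1ccccc1)(c1ccccc1)OC/C=C(\C)CC/C=C(/C)CC/C=C(\C)CO | intermediate
9 | (2E,6Z,10E)-12-{[tert-butyl(diphenyl)silyl]oxy}-2,6,10-trimethyldodeca-2,6,10-trienal | CC(C)(C)[Si](c1ccccc1)(c1ccccc1)OC/C=C(\C)CC/C=C(/C)CC/C=C(\C)C=O | intermediate
10 | racemic (5E,9Z,13E)-15-{[tert-butyl(diphenyl)silyl]oxy}-5,9,13-trimethylpentadeca-5,9,13-trien-1-yn-4-ol | CC(C)(C)[Si](c1ccccc1)(c1ccccc1)OC/C=C(\C)CC/C=C(/C)CC/C=C(\C)C(O)CC#C | intermediate
11 | racemic (6E,10Z,14E)-16-{[tert-butyl(diphenyl)silyl]oxy}-1-(dicyclohexylamino)-6,10,14-trimethylhexadeca-6,10,14-trien-2-yn-5-ol | CC(C)(C)[Si](c1ccccc1)(c1ccccc1)OC/C=C(\C)CC/C=C(/C)CC/C=C(\C)C(O)CC#CCN(C1CCCCC1)C1CCCCC1 | intermediate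
12 | racemic (6E,10Z,14E)-16-{[tert-butyl(diphenyl)silyl]oxy}-6,10,14-trimethylhexadeca-1,2,6,10,14-pentaen-5-ol | CC(C)(C)[Si](c1ccccc1)(c1ccccc1)OC/C=C(\C)CC/C=C(/C)CC/C=C(\C)C(O)CC=C=C | intermediate
13 | (5S,6S,7S,10Z,14E)-16-{[tert-butyl(diphenyl)silyl]oxy}-6,7-epoxy-6,10,14-trimethylhexadeca-1,2,10,14-tetraen-5-ol (erythro) | CC(C)(C)[Si](c1ccccc1)(c1ccccc1)OC/C=C(\C)CC/C=C(/C)CC[C@@H]1O[C@@]1(C)[C@@H](O)CC=C=C | intermediate
14 | (5R,6R,7S,10Z,14E)-16-{[tert-butyl(diphenyl)silyl]oxy}-6,7-epoxy-6,10,14-trimethylhexadeca-1,2,10,14-tetraen-5-yl acetate (threo) | CC(C)(C)[Si](c1ccccc1)(c1ccccc1)OC/C=C(\C)CC/C=C(/C)CC[C@@H]1O[C@@]1(C)[C@H](OC(C)=O)CC=C=C | intermediate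
15 | (2E,6Z,10S,11R,12R)-10,11-epoxy-1-hydroxy-3,7,11-trimethylhexadeca-2,6,14,15-tetraen-12-yl acetate | OC/C=C(\C)CC/C=C(/C)CC[C@@H]1O[C@@]1(C)[C@H](OC(C)=O)CC=C=C | intermediate
16 | (2E,6Z,10S,11R,12R)-10,11-epoxy-3,7,11-trimethyl-1-oxohexadeca-2,6,14,15-tetraen-12-yl acetate | O=C/C=C(\C)CC/C=C(/C)CC[C@@H]1O[C@@]1(C)[C@H](OC(C)=O)CC=C=C | intermediate
17 | DBU-ligated allylnickel carboxylate from 16 and CO2 (drawn as the σ-allyl form: five-membered Ni–O–C16–C15–C17 ring, C14 cis to C17) | O=C/C=C(\C)CC/C=C(/C)CC[C@@H]1O[C@@]1(C)[C@H](OC(C)=O)C/C=C2\C[Ni]OC2=O | intermediate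
18 | divalent nickel chelate of the C2 alkoxide and C16 carboxylate of 19 | C=C1C(=O)O[Ni]O[C@H]2/C=C(\C)CC/C=C(/C)CC[C@@H]3O[C@@]3(C)[C@H](OC(C)=O)C[C@@H]12 | intermediate
19 | 2-[(1S,2S,3E,7Z,11S,12R,13R)-13-acetoxy-11,12-epoxy-2-hydroxy-4,8,12-trimethylcyclotetradeca-3,7-dien-1-yl]prop-2-enoic acid | O[C@H]1/C=C(\C)CC/C=C(/C)CC[C@@H]2O[C@@]2(C)[C@H](OC(C)=O)C[C@H]1C(=C)C(=O)O | intermediate
20 | CNP0146076.3, (1S,2S,3E,7Z,11S,12R,13R)-13-acetoxy-11,12-epoxycembra-3,7,15(17)-trien-16,2-olide | C=C1C(=O)O[C@H]2/C=C(\C)CC/C=C(/C)CC[C@@H]3O[C@@]3(C)[C@H](OC(C)=O)C[C@@H]12 | target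

**Step count:** 13 steps in total; longest linear sequence 13 steps (from nerol).

**Steps most likely to fail**

1. Step 12 (the labelled step). Possible failures: intermolecular allyl transfer leading to oligomers; protonation or β-hydride elimination of the allylnickel before ring closure; diversion of zerovalent nickel by the enal; the wrong facial pairing at C1/C2 relative to C13.

2. Step 9. Possible failure: slow displacement at a carbinol flanked by the quaternary epoxide carbon, so that elimination or retention through participation of the epoxide oxygen competes with inversion. Fallback, setting out from 13 and returning at 14: Dess–Martin oxidation (NaHCO3, CH2Cl2) gives the epoxy ketone F1. Reagent-controlled Corey–Bakshi–Shibata reduction with (S)-2-methyl-CBS-oxazaborolidine and catecholborane at −78 °C, with the quaternary epoxide carbon as the large group, should give the 13R (threo) epoxy alcohol F2. Acetylation (Ac2O, pyridine, DMAP) gives 14. The stereocentre is then set by hydride delivery and not by substitution.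

3. Step 7. Possible failure: stalling at the Mannich base, or thermal and base-induced degradation of the doubly activated carbinol during the prolonged reflux. Fallback, setting out from 9 and returning at 12: buta-1,3-dien-2-ylmagnesium chloride (from chloroprene and Mg, THF, −78 °C to 0 °C) adds to the aldehyde with allylic transposition and installs C14, C1, C15 and C17 as the terminal allene in one C–C bond formation. This bypasses alkyne 10 and needs no heating; a minor dienyl carbinol regioisomer would be removed by chromatography.

**Further compounds**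
F1 | step 9 | (6R,7S,10Z,14E)-16-{[tert-butyl(diphenyl)silyl]oxy}-6,7-epoxy-6,10,14-trimethylhexadeca-1,2,10,14-tetraen-5-one | CC(C)(C)[Si](c1ccccc1)(c1ccccc1)OC/C=C(\C)CC/C=C(/C)CC[C@@H]1O[C@@]1(C)C(=O)CC=C=C
F2 | step 9 | (5R,6S,7S,10Z,14E)-16-{[tert-butyl(diphenyl)silyl]oxy}-6,7-epoxy-6,10,14-trimethylhexadeca-1,2,10,14-tetraen-5-ol (threo) | CC(C)(C)[Si](c1ccccc1)(c1ccccc1)OC/C=C(\C)CC/C=C(/C)CC[C@@H]1O[C@@]1(C)[C@H](O)CC=C=C
F0 | step 7 | none | none
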